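**Retrosynthetic overview**

- Numbering is that of the 2,3-dihydro-1-benzofuran. Ring C is the benzo ring (C3a to C7a), ring B the 3,5-dihydroxyphenyl on C3, ring D the 4-hydroxyphenyl on C2, and ring A the 4-hydroxyphenyl of the ethyl chain on C6. The target is the trans-(2S,3S) isomer, and the last step frees four phenols from their methyl ethers.
- The key disconnection cuts O1–C2 and C2–C3 of the dihydrofuran ring, the only ring of the target made in the route. It is a [4+1] annulation of a ring C ortho-quinone methide (C3=C3a, C7a=O) with the 4-methoxybenzylide of an enantiopure C2-symmetric 2,5-dimethylthiolane, which supplies C2 and ring D.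
- The strategy rests on one feature: C3a sits between two oxygen-bearing carbons, C4 (OH) and C7a (O1). The quinone methide precursor is therefore a 2-(arylsulfonylmethyl)resorcinol with a mirror plane through C3a and C6, so either oxygen can become O1 and the other ends as the C4 phenol, unprotected.
- The resorcinol sulfone comes from 3,5-dihydroxybenzaldehyde: MOM protection, Horner–Wadsworth–Emmons olefination, hydrogenation, lithiation between the two OMOM groups, addition to 3,5-dimethoxybenzaldehyde (its carbonyl carbon becomes C3), then sulfinate with HCl.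
- The sulfonium salt comes from (2R,5R)-hexane-2,5-diol: dimesylate, sodium sulfide (double inversion, which closes the thiolane ring of the reagent), then S-alkylation with 4-methoxybenzyl bromide.

Key step: step 9

Remark (assumption on the chemistry): the benzylide is assumed to offer the quinone methide carbon the same open face it offers an aldehyde carbonyl (aryl turned away from the ring, attack anti to the methyl cis to the ylide carbon, the sense in which the (2R,5R)-sulfide leads to (S,S)-diaryl epoxides). With the inverting closure this maps the (2S,5S)-sulfide onto (2S,3S), hence the (2R,5R)-diol; if the sense proved opposite, the (2S,5S)-diol would go through the same steps.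

**Route**

Step 1
Reactants: 1 3,5-dihydroxybenzaldehyde
Product: 2 3,5-bis(methoxymethoxy)benzaldehyde
Conditions: MOMCl (2.5 equiv), iPr2NEt (3 equiv), CH2Cl2, 0 °C → rt
Reagents that add atoms: chloromethyl methyl ether, COCCl
Why: O-alkylation of both phenols (MOM protection) leaves the aldehyde untouched and installs the two groups that later direct lithiation to the carbon between them.

Step 2
Reactants: 2 3,5-bis(methoxymethoxy)benzaldehyde; 3 diethyl [(4-methoxyphenyl)methyl]phosphonate
Product: 5 1-[(E)-2-(4-methoxyphenyl)ethenyl]-3,5-bis(methoxymethoxy)benzene, via phosphonate carbanion potassium salt 4 (not isolated)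
Conditions: KOtBu (1.3 equiv), THF, 0 °C; then 2, 0 °C → rt
Reagents that add atoms: none
Why: Horner–Wadsworth–Emmons olefination of a non-enolisable aryl aldehyde with a benzylphosphonate carbanion should give the (E)-stilbene, whose geometry is erased in step 3.

Step 3
Reactants: 5 1-[(E)-2-(4-methoxyphenyl)ethenyl]-3,5-bis(methoxymethoxy)benzene
Product: 6 1-[2-(4-methoxyphenyl)ethyl]-3,5-bis(methoxymethoxy)benzene
Conditions: H2 (1 atm), Pd/C (10 wt% Pd on carbon), EtOAc, rt
Reagents that add atoms: none
Why: Heterogeneous catalytic hydrogenation saturates the stilbene C=C, while the aryl methyl ether and the MOM acetals are inert and no benzylic C–O bond is present.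

Step 4
Reactants: 6 1-[2-(4-methoxyphenyl)ethyl]-3,5-bis(methoxymethoxy)benzene; 7 3,5-dimethoxybenzaldehyde
Product: 9 (3,5-dimethoxyphenyl){4-[2-(4-methoxyphenyl)ethyl]-2,6-bis(methoxymethoxy)phenyl}methanol (racemic), via aryllithium 8 (not isolated)
Conditions: n-BuLi (1.15 equiv), THF, 0 °C, 1 h; then 7, −78 °C → rt; H2O
Reagents that add atoms: none
Why: Directed ortho-metalation, in which the two MOM ethers jointly direct n-BuLi to the carbon between them (much faster than lithiation next to the single methoxy of ring A or at the bibenzyl CH2), is followed by 1,2-addition of the aryllithium to the non-enolisable aldehyde to give the racemic benzhydrol.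

Step 5
Reactants: 9 (3,5-dimethoxyphenyl){4-[2-(4-methoxyphenyl)ethyl]-2,6-bis(methoxymethoxy)phenyl}methanol
Product: 11 2-[(3,5-dimethoxyphenyl)(4-methylbenzenesulfonyl)methyl]-5-[2-(4-methoxyphenyl)ethyl]benzene-1,3-diol (racemic), via bis-MOM sulfone 10 (not isolated)
Conditions: 4-MeC6H4SO2Na (5 equiv), conc. aq. HCl, THF/H2O, 0 °C → rt
Reagents that add atoms: sodium 4-methylbenzenesulfinate, Cc1ccc(S(=O)[O-])cc1.[Na+]
Why: Acid ionises the benzhydrol, which carries two ortho alkoxy donors, to a stabilised diarylmethyl cation that sulfinate captures at sulfur (SN1 sulfone formation, the thermodynamic S-alkylation), and the same acid then hydrolyses the two MOM acetals; the benzylic centre is racemic and is destroyed in step 9.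

Step 6
Reactants: 12 (2R,5R)-hexane-2,5-diol
Product: 13 (2R,5R)-hexane-2,5-diyl dimethanesulfonate
Conditions: MsCl (2.4 equiv), Et3N (3 equiv), CH2Cl2, 0 °C
Reagents that add atoms: methanesulfonyl chloride, CS(=O)(=O)Cl
Why: O-Sulfonylation of both secondary alcohols breaks no C–O bond, so both centres are retained and a bis-electrophile results.

Step 7
Reactants: 13 (2R,5R)-hexane-2,5-diyl dimethanesulfonate
Product: 15 (2S,5S)-2,5-dimethylthiolane, via mesyloxy thiolate 14 (not isolated)
Conditions: Na2S·9H2O (1.1 equiv), EtOH, rt; distillation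
Reagents that add atoms: sodium sulfide, [Na+].[Na+].[S-2]
Why: Two SN2 displacements by sulfur (intermolecular, then 5-exo-tet closure), each with inversion, should convert the (2R,5R)-dimesylate into the (2S,5S)-thiolane.

Step 8
Reactants: 15 (2S,5S)-2,5-dimethylthiolane; 16 4-methoxybenzyl bromide
Product: 17 (2S,5S)-1-[(4-methoxyphenyl)methyl]-2,5-dimethylthiolan-1-ium tetrafluoroborate
Conditions: AgBF4 (1.05 equiv), CH2Cl2, 0 °C → rt, dark; filter, precipitate with Et2O
Reagents that add atoms: silver tetrafluoroborate, [Ag+].F[B-](F)(F)F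
Why: S-Alkylation of the sulfide by the benzylic bromide is driven by precipitation of AgBr and leaves a non-nucleophilic counter-ion; because the two ring α-carbons are related by the C2 axis, sulfur is not a stereocentre and a single salt forms.

Step 9
Reactants: 11 2-[(3,5-dimethoxyphenyl)(4-methylbenzenesulfonyl)methyl]-5-[2-(4-methoxyphenyl)ethyl]benzene-1,3-diol; 17 (2S,5S)-1-[(4-methoxyphenyl)methyl]-2,5-dimethylthiolan-1-ium tetrafluoroborate (1.5 equiv)
Product: 21 (2S,3S)-3-(3,5-dimethoxyphenyl)-2-(4-methoxyphenyl)-6-[2-(4-methoxyphenyl)ethyl]-2,3-dihydro-1-benzofuran-4-ol, via sulfonium benzylide 18 (not isolated), via ortho-quinone methide 19 (not isolated), via betaine 20 (not isolated)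
Conditions: Cs2CO3 (3 equiv), CH2Cl2, 0 °C → rt
Reagents that add atoms: none
Why: Cs2CO3 deprotonates one phenol of 11, which expels sulfinate (E1cB) to give ortho-quinone methide 19, and deprotonates salt 17 at its benzylic carbon to give benzylide 18; the ylide carbon adds in a 1,4-sense to the exocyclic methide carbon (C2–C3 bond, ring C re-aromatised) to give betaine 20, whose phenoxide then displaces the thiolane at C2 (O1–C2 bond). The closest known reaction is the [4+1] annulation of sulfonium ylides with ortho-quinone methides released by carbonate base from 2-(1-tosylalkyl)phenols, which gives trans-2,3-dihydrobenzofurans; here the enantiopure C2-symmetric thiolane only takes the place of the achiral sulfide. The dihydrofuran ring closes by 5-exo-tet SN2 with inversion at C2. C2 is set by the thiolane: the benzylide turns its aryl group away from the ring, the methyl cis to the ylide carbon blocks one face, C3 bonds to the other, and the inverting closure should then give 2S from the (2S,5S)-sulfide; C3 follows from C2 because the betaine that closes with the two aryl groups on opposite faces of the forming ring does so faster than the one leading to cis, which can revert. The step needs enantiofacial and trans selectivity but no site selectivity, since the two phenols of 11 are equivalent by symmetry and whichever becomes O1 the other ends as the C4 hydroxyl; the aryl group on the methide carbon stabilises 19 long enough for capture.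

Step 10
Reactants: 21 (2S,3S)-3-(3,5-dimethoxyphenyl)-2-(4-methoxyphenyl)-6-[2-(4-methoxyphenyl)ethyl]-2,3-dihydro-1-benzofuran-4-ol
Product: 22 (2S,3S)-3-(3,5-dihydroxyphenyl)-2-(4-hydroxyphenyl)-6-[2-(4-hydroxyphenyl)ethyl]-2,3-dihydro-1-benzofuran-4-ol (CNP0315602.1)
Conditions: BBr3 (10 equiv), CH2Cl2, −78 °C → 0 °C; then H2O
Reagents that add atoms: none
Why: Lewis-acid cleavage of aryl methyl ethers (BBr3, bromide attack at methyl) should free the four phenols without touching C2 or C3, and the saturated C6 side chain offers no alkene to trap a transient C2 cation, so the trans-(2S,3S) arrangement is kept.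

**Compound list**

1 | 3,5-dihydroxybenzaldehyde | O=Cc1cc(O)cc(O)c1 | starting material
2 | 3,5-bis(methoxymethoxy)benzaldehyde | COCOc1cc(C=O)cc(OCOC)c1 | intermediate
3 | diethyl [(4-methoxyphenyl)methyl]phosphonate | CCOP(=O)(Cc1ccc(OC)cc1)OCC | starting material
4 | potassium salt of the carbanion of diethyl [(4-methoxyphenyl)methyl]phosphonate | CCOP(=O)(OCC)[CH-]c1ccc(OC)cc1.[K+] | intermediate (not isolated)
5 | 1-[(E)-2-(4-methoxyphenyl)ethenyl]-3,5-bis(methoxymethoxy)benzene | COCOc1cc(/C=C/c2ccc(OC)cc2)cc(OCOC)c1 | intermediate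
6 | 1-[2-(4-methoxyphenyl)ethyl]-3,5-bis(methoxymethoxy)benzene | COCOc1cc(CCc2ccc(OC)cc2)cc(OCOC)c1 | intermediate
7 | 3,5-dimethoxybenzaldehyde | COc1cc(C=O)cc(OC)c1 | starting material
8 | {4-[2-(4-methoxyphenyl)ethyl]-2,6-bis(methoxymethoxy)phenyl}lithium | [Li]c1c(OCOC)cc(CCc2ccc(OC)cc2)cc1OCOC | intermediate (not isolated)
9 | (3,5-dimethoxyphenyl){4-[2-(4-methoxyphenyl)ethyl]-2,6-bis(methoxymethoxy)phenyl}methanol (racemic) | COCOc1cc(CCc2ccc(OC)cc2)cc(OCOC)c1C(O)c1cc(OC)cc(OC)c1 | intermediate
10 | 2-[(3,5-dimethoxyphenyl)(4-methylbenzenesulfonyl)methyl]-5-[2-(4-methoxyphenyl)ethyl]-1,3-bis(methoxymethoxy)benzene (racemic) | COCOc1cc(CCc2ccc(OC)cc2)cc(OCOC)c1C(c1cc(OC)cc(OC)c1)S(=O)(=O)c1ccc(C)cc1 | intermediate (not isolated)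
11 | 2-[(3,5-dimethoxyphenyl)(4-methylbenzenesulfonyl)methyl]-5-[2-(4-methoxyphenyl)ethyl]benzene-1,3-diol (racemic) | COc1ccc(CCc2cc(O)c(C(c3cc(OC)cc(OC)c3)S(=O)(=O)c3ccc(C)cc3)c(O)c2)cc1 | intermediate
12 | (2R,5R)-hexane-2,5-diol | C[C@@H](O)CC[C@@H](C)O | starting material
13 | (2R,5R)-hexane-2,5-diyl dimethanesulfonate | C[C@@H](OS(C)(=O)=O)CC[C@@H](C)OS(C)(=O)=O | intermediate
14 | sodium (2S,5R)-5-[(methanesulfonyl)oxy]hexane-2-thiolate | C[C@H]([S-])CC[C@@H](C)OS(C)(=O)=O.[Na+] | intermediate (not isolated)
15 | (2S,5S)-2,5-dimethylthiolane | C[C@H]1CC[C@H](C)S1 | intermediate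
16 | 4-methoxybenzyl bromide | COc1ccc(CBr)cc1 | starting material
17 | (2S,5S)-1-[(4-methoxyphenyl)methyl]-2,5-dimethylthiolan-1-ium tetrafluoroborate | C[C@H]1CC[C@H](C)[S+]1Cc1ccc(OC)cc1.F[B-](F)(F)F | intermediate
18 | [(2S,5S)-2,5-dimethylthiolan-1-ium-1-yl](4-methoxyphenyl)methanide (sulfonium benzylide) | C[C@H]1CC[C@H](C)[S+]1[CH-]c1ccc(OC)cc1 | intermediate (not isolated)
19 | 6-[(3,5-dimethoxyphenyl)methylidene]-5-hydroxy-3-[2-(4-methoxyphenyl)ethyl]cyclohexa-2,4-dien-1-one (ortho-quinone methide) | O=C1C=C(CCc2ccc(OC)cc2)C=C(O)C1=Cc1cc(OC)cc(OC)c1 | intermediate (not isolated)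
20 | betaine: 2-{(1S,2R)-1-(3,5-dimethoxyphenyl)-2-[(2S,5S)-2,5-dimethylthiolan-1-ium-1-yl]-2-(4-methoxyphenyl)ethyl}-3-hydroxy-5-[2-(4-methoxyphenyl)ethyl]phenolate | C[C@H]1CC[C@H](C)[S+]1[C@@H](c1ccc(OC)cc1)[C@@H](c1cc(OC)cc(OC)c1)c1c([O-])cc(CCc2ccc(OC)cc2)cc1O | intermediate (not isolated)
21 | (2S,3S)-3-(3,5-dimethoxyphenyl)-2-(4-methoxyphenyl)-6-[2-(4-methoxyphenyl)ethyl]-2,3-dihydro-1-benzofuran-4-ol | COc1ccc(CCc2cc(O)c3c(c2)O[C@H](c2ccc(OC)cc2)[C@H]3c2cc(OC)cc(OC)c2)cc1 | intermediate
22 | (2S,3S)-3-(3,5-dihydroxyphenyl)-2-(4-hydroxyphenyl)-6-[2-(4-hydroxyphenyl)ethyl]-2,3-dihydro-1-benzofuran-4-ol | Oc1ccc(CCc2cc(O)c3c(c2)O[C@H](c2ccc(O)cc2)[C@H]3c2cc(O)cc(O)c2)cc1 | target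

**Step count**

Total steps: 10. Longest linear sequence: 7 steps (steps 1, 2, 3, 4, 5, 9, 10, from 3,5-dihydroxybenzaldehyde); the sulfonium branch (steps 6, 7, 8) joins at step 9.

**Steps most likely to fail**

Step 9. The thiolane may discriminate poorly between the two faces of the benzylide carbon when the electrophile is a quinone methide (addition through the minor ylide rotamer, or a reversible first addition), so the trans product would form with low enantiomeric purity. A lesser concern is O-benzylation of the spectator phenoxide by the salt. The fallback sets out from 11 and gives up reagent control. Thiolane, 16 and AgBF4 (as in step 8) give 1-[(4-methoxyphenyl)methyl]thiolan-1-ium tetrafluoroborate F1. With 11 and Cs2CO3 in CH2Cl2 this is the known racemic, trans-selective annulation and should give racemic trans-3-(3,5-dimethoxyphenyl)-2-(4-methoxyphenyl)-6-[2-(4-methoxyphenyl)ethyl]-2,3-dihydro-1-benzofuran-4-ol F2. The enantiomers are separated by preparative HPLC on a cellulose tris(3,5-dimethylphenylcarbamate) phase, and the (2S,3S) enantiomer rejoins the route at 21.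

Step 5. Once the phenols are free, the diarylmethyl cation can alkylate the resorcinol ring of a second molecule (Friedel–Crafts oligomerisation) faster than sulfinate captures it, and formaldehyde released from the MOM groups can hydroxymethylate the same ring. The fallback sets out from 9 and separates the two events. Freshly prepared 4-methylbenzenesulfinic acid in CH2Cl2 at rt should give the bis-MOM sulfone 10, which is isolated with the phenols still masked. The MOM groups are then removed with ZnBr2 and n-PrSH in CH2Cl2 at 0 °C, where the thiol takes up the methoxymethyl unit as a dithioacetal and no protic acid is present. The route is rejoined at 11. This fallback makes no compound outside the list (F0).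

Step 10. During the long exposure needed for four methyl ethers, BBr3 may ionise the C2–O1 benzylic ether (assisted by the para oxygen of ring D), followed by loss of the C3 proton or intermolecular Friedel–Crafts capture, which would erode the C3 configuration or the material. The fallback sets out from 2 and carries benzyl ethers in place of the four methyl ethers, so that the last step is a neutral hydrogenolysis.
- Olefination of 2 with diethyl {[4-(benzyloxy)phenyl]methyl}phosphonate (KOtBu, THF) gives 1-[(E)-2-[4-(benzyloxy)phenyl]ethenyl]-3,5-bis(methoxymethoxy)benzene F3.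
- Diimide reduction (4-methylbenzenesulfonohydrazide, NaOAc, DME/H2O, reflux) gives 1-{2-[4-(benzyloxy)phenyl]ethyl}-3,5-bis(methoxymethoxy)benzene F4 with the benzyl ether intact.
- Lithiation as in step 4 (kept short at −20 to 0 °C) and addition to 3,5-bis(benzyloxy)benzaldehyde give [3,5-bis(benzyloxy)phenyl]{4-[2-(4-(benzyloxy)phenyl)ethyl]-2,6-bis(methoxymethoxy)phenyl}methanol F5.
- Sulfinate and HCl as in step 5 give 2-{[3,5-bis(benzyloxy)phenyl](4-methylbenzenesulfonyl)methyl}-5-{2-[4-(benzyloxy)phenyl]ethyl}benzene-1,3-diol F6.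
- Sulfide 15, 1-(benzyloxy)-4-(bromomethyl)benzene and AgBF4 give (2S,5S)-1-{[4-(benzyloxy)phenyl]methyl}-2,5-dimethylthiolan-1-ium tetrafluoroborate F7.
- Annulation of F6 with F7 as in step 9 gives (2S,3S)-3-[3,5-bis(benzyloxy)phenyl]-2-[4-(benzyloxy)phenyl]-6-{2-[4-(benzyloxy)phenyl]ethyl}-2,3-dihydro-1-benzofuran-4-ol F8.
- Hydrogenolysis (H2, 1 atm, Pd/C, EtOAc/MeOH, rt, stopped after uptake of four equivalents) removes the four benzyl groups and comes back to the route at 22.

Further compounds
F1 | step 9 | 1-[(4-methoxyphenyl)methyl]thiolan-1-ium tetrafluoroborate | COc1ccc(C[S+]2CCCC2)cc1.F[B-](F)(F)F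
F2 | step 9 | racemic trans-3-(3,5-dimethoxyphenyl)-2-(4-methoxyphenyl)-6-[2-(4-methoxyphenyl)ethyl]-2,3-dihydro-1-benzofuran-4-ol ((2S,3S) and (2R,3R)) | COc1ccc(CCc2cc(O)c3c(c2)O[C@H](c2ccc(OC)cc2)[C@H]3c2cc(OC)cc(OC)c2)cc1.COc1ccc(CCc2cc(O)c3c(c2)O[C@@H](c2ccc(OC)cc2)[C@@H]3c2cc(OC)cc(OC)c2)cc1
F0 | step 5 | none | none
F3 | step 10 | 1-[(E)-2-[4-(benzyloxy)phenyl]ethenyl]-3,5-bis(methoxymethoxy)benzene | COCOc1cc(/C=C/c2ccc(OCc3ccccc3)cc2)cc(OCOC)c1
F4 | step 10 | 1-{2-[4-(benzyloxy)phenyl]ethyl}-3,5-bis(methoxymethoxy)benzene | COCOc1cc(CCc2ccc(OCc3ccccc3)cc2)cc(OCOC)c1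
F5 | step 10 | [3,5-bis(benzyloxy)phenyl]{4-[2-(4-(benzyloxy)phenyl)ethyl]-2,6-bis(methoxymethoxy)phenyl}methanol (racemic) | COCOc1cc(CCc2ccc(OCc3ccccc3)cc2)cc(OCOC)c1C(O)c1cc(OCc2ccccc2)cc(OCc2ccccc2)c1
F6 | step 10 | 2-{[3,5-bis(benzyloxy)phenyl](4-methylbenzenesulfonyl)methyl}-5-{2-[4-(benzyloxy)phenyl]ethyl}benzene-1,3-diol (racemic) | Cc1ccc(cc1)S(=O)(=O)C(c1cc(OCc2ccccc2)cc(OCc2ccccc2)c1)c1c(O)cc(CCc2ccc(OCc3ccccc3)cc2)cc1O
F7 | step 10 | (2S,5S)-1-{[4-(benzyloxy)phenyl]methyl}-2,5-dimethylthiolan-1-ium tetrafluoroborate | C[C@H]1CC[C@H](C)[S+]1Cc1ccc(OCc2ccccc2)cc1.F[B-](F)(F)F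
F8 | step 10 | (2S,3S)-3-[3,5-bis(benzyloxy)phenyl]-2-[4-(benzyloxy)phenyl]-6-{2-[4-(benzyloxy)phenyl]ethyl}-2,3-dihydro-1-benzofuran-4-ol | c1ccccc1COc1ccc(CCc2cc(O)c3c(c2)O[C@H](c2ccc(OCc4ccccc4)cc2)[C@H]3c2cc(OCc4ccccc4)cc(OCc4ccccc4)c2)cc1
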